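The easy step comes first: substrate leaves by two first-order steps, and you asked for a quick number, so I start from those.

    substrate → intermediate A (k1 = 0.11 h⁻¹)
    substrate → intermediate B (k2 = 0.050 h⁻¹)
    intermediate A ⇌ intermediate C (K3 = 0.34, k3 = 0.013 h⁻¹)
    intermediate B → intermediate D (k4 = 0.036 h⁻¹)
    intermediate B → target (k5 = 0.029 h⁻¹)
    intermediate D ⇌ intermediate E (K6 = 0.27, k6 = 0.030 h⁻¹)
    substrate + intermediate D → side product (k7 = 16 M⁻¹ h⁻¹)
    crystals ⇌ target, rate k8*(cs8 - [target]) while solid is left; crystals form when [target] > cs8 (cs8 = 6.5 mM, k8 = 2.3 h⁻¹)

| setting | Friday's | Sunday's | Thursday's |
|---|---|---|---|
| substrate | 3.0 mM | 10 mM | 30 mM |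
| time | 25 h | 25 h | 25 h |

* [target] (only what is free in solution) at the end for Friday's, Sunday's, Thursday's, in this order
* the course of these numbers from the first flask to the last (falls, then rises / rises all the way / falls all the way / rises, then falls / hardly changes)

- in percentages every species weighs as the substrate in it: one side product counts as two
- for target the crystals are counted in
- as a solid, counted per litre of solution: crystals
- the concentration of target that is asked is that of its free form alone
- "hardly changes" means that all values lie within two and a half points (for a concentration: within two and a half percent of the largest)
- run time (Friday's): 25 h

Substrate falls with the exit constant 0.160 h⁻¹, and the step to intermediate B takes 0.050 h⁻¹ of that. Intermediate B falls with its own exit constant 0.0650 h⁻¹, which is slower, and 0.029 h⁻¹ of it goes to target. Nothing from intermediates A, C, D or E returns to intermediate B, and I set step 7 aside as an assumption, so in this picture I have a plain first-order chain. Then c(intermediate B) is a difference of two exponentials, and the rate of target formation is 0.029 h⁻¹ times it, which I can integrate in closed form. I multiply 0.029 h⁻¹ by 0.050 h⁻¹ and divide by the difference of the exit constants. That factor goes on a bracket: for intermediate B, one minus the exponential of its exit constant times 25 h, over that constant; from this I subtract the same term for substrate. This gives 9.49% for the charge yield, the fraction of the charge standing as target at the end. It holds for any charge in this first-order picture, so I commit to 0.285 mM, 0.949 mM and 2.85 mM. The same charge yield multiplies a charge that goes up from each flask to the next, so the course I commit to is rises all the way. The last of these is under the solubility of 6.5 mM, so I expect no crystals.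

Your forecast gives 0.284 mM, 0.937 mM and 2.75 mM, with the course rises all the way, on the ground that “The free target therefore scales almost in proportion to the starting substrate”. On Thursday's flask my figure stands above yours, by 0.0980 mM.

The simulation gives 0.284 mM, 0.941 mM and 2.79 mM, with the course rises all the way.

Thursday's flask holds 9.30% of its charge as target against my charge yield of 9.49%, and crystals stand at 0%. Two things acting together hold that target down, each only a part of it: the step from intermediate B to intermediate D and the time given. Thursday's run without that step ends at 3.87 mM, and the run ten times as long ends at 4.02 mM. Striking the step from my quantity gives 12.9%, hence 3.87 mM for Thursday's flask and 0.387 mM for Friday's, whose simulated run without the step ends at 0.387 mM.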